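The ring numbering is that of cembrane. C1 carries the isopropenyl group, C2 the ring acetate, C4 the acetoxymethyl carbon C18, C7 the hydroxyl and C8 the methylidene C19. The oxygens on C18 and C7 are 1,5-related through C4–C5–C6 of the 14-membered ring. This is a Michael retron that keeps C3=C4 (Rauhut–Currier pattern). The ring is closed at C4–C5: an acyclic (Z)-α-stannyl enal (C18 = CHO) is transmetallated to copper and adds to the vinyl ketone C5=C6–C7=O. One operation builds the carbocycle with the C3=C4 geometry intact. It leaves C18 and C7 as carbonyls, so both C7 epimers made earlier converge and one CBS reduction sets C7.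

Key step: step 12

Remark: 6–9 are racemic at C7 and 13–17 are mixtures of both C7 epimers; C7 is left undefined in their SMILES because step 11 erases it. C2 is R by the CIP rules in 13–19 and S from 20 on, with the same spatial arrangement.

Step 1
Reactants: 1 (E)-geranylacetone
Product: 3 (5E)-6,10-dimethylundeca-1,5,9-trien-2-yl triflate, via lithium enolate 2 (not isolated)
Conditions: LiN(iPr)2 (LDA), THF, −78 °C; PhNTf2, −78 to 0 °C
Reagents that add atoms: N-phenylbis(trifluoromethanesulfonimide) O=S(=O)(N(c1ccccc1)S(=O)(=O)C(F)(F)F)C(F)(F)F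
Why: Kinetic enolisation of the methyl ketone on its CH3 side followed by O-sulfonylation (enol triflate formation) fixes the later C8=C19 methylidene.

Step 2
Reactants: 3 enol triflate; 4 acrolein
Product: 6 rac-(7E)-8,12-dimethyl-4-methylidenetrideca-1,7,11-trien-3-ol, via alkenylchromium dichloride 5 (not isolated)
Conditions: CrCl2, NiCl2 (cat.), DMF, 23 °C
Reagents that add atoms: none
Why: In this Nozaki–Hiyama–Kishi coupling, nickel-catalysed formation of alkenylchromium 5 and its 1,2-addition to acrolein should give the bis-allylic alcohol, and its racemic C7 centre is harmless because step 11 erases it.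

Step 3
Reactants: 6 divinyl carbinol
Product: 7 TBS ether of 6
Conditions: TBSCl, imidazole, DMF, 23 °C
Reagents that add atoms: tert-butyldimethylsilyl chloride CC(C)(C)[Si](C)(C)Cl
Why: Silyl ether protection masks the C7 hydroxyl through the oxidation, borylation and acetylation steps.

Step 4
Reactants: 7 TBS ether
Product: 8 (2E,6E)-11-(tert-butyldimethylsilyloxy)-2,6-dimethyl-10-methylidenetrideca-2,6,12-trien-1-ol
Conditions: SeO2 (cat.), t-BuOOH, salicylic acid (cat.), CH2Cl2, 0 °C, stopped at partial conversion
Reagents that add atoms: tert-butyl hydroperoxide CC(C)(C)OO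
Why: The Riley allylic oxidation (ene reaction, then [2,3]-sigmatropic shift) attacks the electron-rich terminal trisubstituted alkene at its E-methyl group and should give the E-allylic alcohol at C16.

Step 5
Reactants: 8 allylic alcohol
Product: 9 pinacol (2E,6E)-allylboronate (boron on C16)
Conditions: B2pin2, Pd(MeCN)4(BF4)2 (cat.), DMSO/MeOH, 40 °C
Reagents that add atoms: bis(pinacolato)diboron CC1(C)OB(OC1(C)C)B1OC(C)(C)C(C)(C)O1
Why: Palladium-catalysed borylation of an allylic alcohol through a π-allylpalladium intermediate places boron on the unhindered terminus C16 and should keep the E-trisubstituted alkene.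

Step 6
Reactants: 10 tert-butyldimethyl(prop-2-yn-1-yloxy)silane
Product: 12 4-(tert-butyldimethylsilyloxy)but-2-ynal, via lithium acetylide 11 (not isolated)
Conditions: n-BuLi, THF, −78 °C; DMF; aq KH2PO4
Reagents that add atoms: N,N-dimethylformamide CN(C)C=O
Why: Formylation of a lithium acetylide with DMF gives the ynal that supplies C2, C3, C4 and C18.

Step 7
Reactants: 9 allylboronate; 12 ynal
Product: 14 (1R,2R)-anti propargylic alcohol bis-TBS ether, via borate ester 13 (not isolated)
Conditions: (R)-TRIP phosphoric acid (10 mol %), 4 Å MS, toluene, −40 °C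
Reagents that add atoms: none
Why: This chiral phosphoric acid-catalysed allylboration runs through a closed Zimmerman–Traxler chair, in which the E-boronate sets the C1/C2 anti relationship and creates the isopropenyl group by allyl transposition, while (R)-TRIP directs attack to the Re face of 12 and so sets the absolute configuration.

Step 8
Reactants: 14 propargylic alcohol
Product: 15 C2 acetate of 14
Conditions: Ac2O, Et3N, DMAP (cat.), CH2Cl2, 0 °C
Reagents that add atoms: acetic anhydride CC(=O)OC(C)=O
Why: DMAP-catalysed acylation installs the C2 acetate of the target while the two other oxygens are still silylated.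

Step 9
Reactants: 15 acetate
Product: 16 C7,C18-diol (C2 acetate, C3≡C4 alkyne)
Conditions: Bu4NF, AcOH, THF, 23 °C
Reagents that add atoms: none
Why: Fluoride-induced desilylation, buffered with AcOH to protect the acetate, frees the C18 and C7 hydroxyls in one operation.

Step 10
Reactants: 16 alkyne diol
Product: 17 (Z)-C4-tributylstannyl alkene diol (tin cis to C2)
Conditions: Bu3SnH (slow addition), [Cp*RuCl]4 (cat.), CH2Cl2, 23 °C
Reagents that add atoms: tributyltin hydride CCCC[SnH](CCCC)CCCC
Why: In this ruthenium-catalysed trans-hydrostannation, hydrogen bonding of the free propargylic C18–OH to the chloride ligand steers tin to the proximal carbon C4, trans addition places it cis to C2, and alkenes are not touched.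

Step 11
Reactants: 17 stannyl diol
Product: 18 (Z)-α-stannyl enal with a vinyl ketone terminus
Conditions: MnO2 (excess), CH2Cl2, 23 °C
Reagents that add atoms: none
Why: MnO2 oxidation of allylic alcohols converts both carbinols at once, which creates the donor (α-stannyl enal) and the acceptor (vinyl ketone) and merges the two C7 epimers into one compound.

Step 12
Reactants: 18 stannyl enal vinyl ketone
Product: 21 (1R,2S)-macrocyclic keto enal, via alkenylcopper 19 (not isolated), via copper enolate 20 (not isolated)
Conditions: Cu(O2CC4H3S) (copper thiophene-2-carboxylate, CuTC, 3 equiv), NMP, 0 to 23 °C, 18 added by syringe pump (final 1 mM); aq NH4Cl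
Reagents that add atoms: none
Why: Proposed new method: tin-to-copper exchange, driven by formation of the tin carboxylate, turns the C4–Sn bond of 18 into alkenylcopper 19 (a C-bound copper allenolate), which adds through C4 to the unsubstituted terminus C5 of the vinyl ketone and gives enolate 20, protonated at C6 on work-up. The closest known reaction type is the CuCl-mediated intramolecular conjugate addition of alkenylstannanes to enones, shown for five- and six-membered rings but not for a macrocycle or an α-formyl alkenyl donor. The 14-membered carbocycle closes in the 14-endo-trig mode. No stereocentre is formed; the C3=C4 geometry follows from retention at C4, and should 19 lose it through its allenolate form, the enal with C2 trans to CHO is also the thermodynamic isomer, so both paths converge. The step needs C5 over the second acceptor terminus C19 (secured by the α-substituent on C8 and by the more strained 12-membered alternative), cyclisation over oligomerisation or homocoupling (slow addition at high dilution), and no attack on the C15=C16 isopropenyl group. That last point is why copper is chosen: alkenylcopper does not carbometallate unactivated alkenes, whereas a C4–palladium species cis to C2 would be set up for 5-exo-trig insertion into C15=C16.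

Step 13
Reactants: 21 keto enal
Product: 22 (1R,2S,7R)-C7,C18-diol
Conditions: (S)-Me-CBS oxazaborolidine, catecholborane, toluene, −78 °C; MeOH, pH 7 buffer
Reagents that add atoms: none
Why: In this Corey–Bakshi–Shibata reduction, with the branched alkenyl flank C8 as the large group and C6H2 as the small group, the (S)-catalyst should deliver hydride to give (7R), the aldehyde is reduced to the C18 alcohol in the same pot, and catecholborane at low temperature spares the alkenes.

Step 14
Reactants: 22 diol
Product: 23 target CNP0077636.1
Conditions: AcCl (1 equiv), 2,4,6-collidine, CH2Cl2, −78 °C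
Reagents that add atoms: acetyl chloride CC(=O)Cl
Why: In this chemoselective acylation the unhindered primary allylic C18–OH should react far faster than the secondary C7–OH flanked by C8, which gives the target.

Compound list
1 | (E)-geranylacetone, (5E)-6,10-dimethylundeca-5,9-dien-2-one | CC(=O)CC/C=C(\C)CCC=C(C)C | starting material
2 | terminal lithium enolate of 1 | [Li]OC(=C)CC/C=C(\C)CCC=C(C)C | intermediate
3 | (5E)-6,10-dimethylundeca-1,5,9-trien-2-yl triflate | C=C(OS(=O)(=O)C(F)(F)F)CC/C=C(\C)CCC=C(C)C | intermediate
4 | acrolein | C=CC=O | starting material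
5 | alkenylchromium dichloride from 3 | C=C([Cr](Cl)Cl)CC/C=C(\C)CCC=C(C)C | intermediate
6 | rac-(7E)-8,12-dimethyl-4-methylidenetrideca-1,7,11-trien-3-ol | C=CC(O)C(=C)CC/C=C(\C)CCC=C(C)C | intermediate
7 | TBS ether of 6 | C=CC(O[Si](C)(C)C(C)(C)C)C(=C)CC/C=C(\C)CCC=C(C)C | intermediate
8 | (2E,6E)-11-(tert-butyldimethylsilyloxy)-2,6-dimethyl-10-methylidenetrideca-2,6,12-trien-1-ol | C=CC(O[Si](C)(C)C(C)(C)C)C(=C)CC/C=C(\C)CC/C=C(\C)CO | intermediate
9 | pinacol (2E,6E)-allylboronate derived from 8 | C=CC(O[Si](C)(C)C(C)(C)C)C(=C)CC/C=C(\C)CC/C=C(\C)CB1OC(C)(C)C(C)(C)O1 | intermediate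
10 | tert-butyldimethyl(prop-2-yn-1-yloxy)silane | C#CCO[Si](C)(C)C(C)(C)C | starting material
11 | lithium acetylide of 10 | [Li]C#CCO[Si](C)(C)C(C)(C)C | intermediate
12 | 4-(tert-butyldimethylsilyloxy)but-2-ynal | O=CC#CCO[Si](C)(C)C(C)(C)C | intermediate
13 | pinacol borate ester of 14 | C=CC(O[Si](C)(C)C(C)(C)C)C(=C)CC/C=C(\C)CC[C@H](C(=C)C)[C@@H](OB1OC(C)(C)C(C)(C)O1)C#CCO[Si](C)(C)C(C)(C)C | intermediate
14 | seco-cembrane: (1R)-isopropenyl, (2R)-OH (anti), C3≡C4, C18–OTBS, C7–OTBS, C5=C6 vinyl, C8=C19, (11E) | C=CC(O[Si](C)(C)C(C)(C)C)C(=C)CC/C=C(\C)CC[C@H](C(=C)C)[C@@H](O)C#CCO[Si](C)(C)C(C)(C)C | intermediate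
15 | C2 acetate of 14 | C=CC(O[Si](C)(C)C(C)(C)C)C(=C)CC/C=C(\C)CC[C@H](C(=C)C)[C@@H](OC(C)=O)C#CCO[Si](C)(C)C(C)(C)C | intermediate
16 | C7,C18-diol, C2 acetate, C3≡C4 alkyne | C=CC(O)C(=C)CC/C=C(\C)CC[C@H](C(=C)C)[C@@H](OC(C)=O)C#CCO | intermediate
17 | (3Z)-C4-tributylstannyl alkene, C7,C18-diol, C2 acetate | C=CC(O)C(=C)CC/C=C(\C)CC[C@H](C(=C)C)[C@@H](OC(C)=O)/C=C(/CO)[Sn](CCCC)(CCCC)CCCC | intermediate
18 | (3Z)-α-stannyl enal (C18 = CHO) with vinyl ketone C5=C6–C7=O | C=CC(=O)C(=C)CC/C=C(\C)CC[C@H](C(=C)C)[C@@H](OC(C)=O)/C=C(/C=O)[Sn](CCCC)(CCCC)CCCC | intermediate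
19 | C4-alkenylcopper (copper allenolate) from 18 | C=CC(=O)C(=C)CC/C=C(\C)CC[C@H](C(=C)C)[C@@H](OC(C)=O)/C=C(/C=O)[Cu] | intermediate
20 | macrocyclic copper enolate (C6=C7–OCu) | C=C1CC/C=C(\C)CC[C@H](C(=C)C)[C@@H](OC(C)=O)/C=C(/C=O)CC=C1O[Cu] | intermediate
21 | (1R,2S)-2-acetoxy-7-oxocembra-3,8(19),11,15-tetraen-18-al, C2 trans to CHO, (11E) | C=C1CC/C=C(\C)CC[C@H](C(=C)C)[C@@H](OC(C)=O)/C=C(/C=O)CCC1=O | intermediate
22 | (1R,2S,7R)-2-acetoxycembra-3,8(19),11,15-tetraene-7,18-diol | C=C1CC/C=C(\C)CC[C@H](C(=C)C)[C@@H](OC(C)=O)/C=C(/CO)CC[C@H]1O | intermediate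
23 | (1R,2S,7R)-2,18-diacetoxycembra-3,8(19),11,15-tetraen-7-ol, CNP0077636.1 | C=C1CC/C=C(\C)CC[C@H](C(=C)C)[C@@H](OC(C)=O)/C=C(/COC(C)=O)CC[C@H]1O | target

Total step count: 14. Longest linear sequence: 13 steps (steps 1–5 and 7–14, from 1).

Steps most likely to fail

1. Step 12 (labelled step). The alkenylcopper may be protonated, may homocouple or may add intermolecularly before the slow ring closure, and the dienone may polymerise.
   - The fallback sets out from diol 16 and uses known chemistry.
   - A ruthenium-catalysed Alder-ene type coupling of the alkyne with the allylic alcohol ([CpRu(MeCN)3]PF6, acetone, high dilution) would form the same C4–C5 bond. It proceeds through a ruthenacyclopentene and β-hydride elimination of the C7 carbinol hydrogen.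
   - This gives, by cis addition, the macrocyclic hydroxy ketone with C18 cis to C2 F1.
   - MnO2 would oxidise it to the geometric isomer of the enal F2.
   - Nucleophilic catalysis (DMAP, CH2Cl2) would equilibrate F2 by addition, rotation and elimination to the more stable enal. The route is rejoined at 21.

2. Step 7. Uncatalysed background allylboration of the very electrophilic ynal, and any loss of E geometry in 9, would erode enantio- and diastereoselectivity.
   - The fallback sets out from 8. An Appel reaction (CBr4, PPh3) would give the allylic bromide F3.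
   - F3 would be added to 12 in a Nozaki–Hiyama allylation with CrCl2, a chiral oxazoline–sulfonamide ligand and Et3N in THF.
   - The equilibrating allylchromium reagent reacts through a chair that gives the anti adduct whatever the allyl geometry. The route is rejoined at 14.

3. Step 13. Facial selectivity may be poor because both flanks of the ketone are ring members, and conjugate reduction of the α-methylidene ketone may compete.
   - The fallback sets out from 21. A Luche reduction (NaBH4, CeCl3·7H2O, MeOH, −78 °C) under substrate control would give 22 together with its C7 epimer F4.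
   - The two are diastereomers and separable by chromatography.
   - F4 would be re-oxidised with MnO2 to 21 and recycled. The route is rejoined at 22.

Further compounds
F1 | step 12 | (1R,2S)-2-acetoxy-18-hydroxycembra-3,8(19),11,15-tetraen-7-one with C18 cis to C2 | C=C1CC/C=C(\C)CC[C@H](C(=C)C)[C@@H](OC(C)=O)/C=C(\CO)CCC1=O
F2 | step 12 | C3=C4 geometric isomer of 21 (CHO cis to C2) | C=C1CC/C=C(\C)CC[C@H](C(=C)C)[C@@H](OC(C)=O)/C=C(\C=O)CCC1=O
F3 | step 7 | (2E,6E)-allylic bromide derived from 8 | C=CC(O[Si](C)(C)C(C)(C)C)C(=C)CC/C=C(\C)CC/C=C(\C)CBr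
F4 | step 13 | (7S)-epimer of 22 | C=C1CC/C=C(\C)CC[C@H](C(=C)C)[C@@H](OC(C)=O)/C=C(/CO)CC[C@@H]1O
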